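It is impossible to read from one point on a curve both how fast left-handed product forms and how much substrate is lost beside it, so I read the earlier runs by their shape.

| setting | west | south-east | north-east | spring | dusk | dawn | midnight |
|---|---|---|---|---|---|---|---|
| left-handed substrate | 0.011 M | 0.011 M | 0.022 M | 0.011 M | 0.011 M | 0.011 M | 0.011 M |
| right-handed substrate | 0.011 M | 0.011 M | 0.022 M | 0.011 M | 0.011 M | 0.011 M | 0.011 M |
| solid reagent | 4.2 equiv | 6.6 equiv | 3 equiv | 3.00 equiv | 3.00 equiv | 3.00 equiv | 3.00 equiv |
| temperature | −30 °C | 0 °C | −30 °C | 25 °C |  | 0 °C | −25 °C |
| remark | run made earlier | run made earlier | run made earlier |  | at 25 °C until 10 min, from then on at −25 °C |  |  |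
| time |  |  |  | 15 min | 15 min | 15 min | 15 min |

| run | time / min | left-handed product / % |
|---|---|---|
| west | 10.0 | 3.9 |
| west | 25.0 | 8.2 |
| west | 60.0 | 18.4 |
| west | 150 | 30.1 |
| south-east | 3.00 | 5.4 |
| south-east | 10.0 | 14.3 |
| south-east | 20.0 | 19.3 |
| south-east | 30.0 | 21.0 |
| north-east | 10.0 | 2.9 |
| north-east | 25.0 | 8.6 |
| north-east | 60.0 | 19.5 |
| north-east | 150 | 31.9 |

(each reading ± 1 percentage point)

- coupling partner is single-handed; left-handed substrate and right-handed substrate are mirror images of each other, charged as a racemate, each of them at the stated concentration
- solid reagent is a solid; its amount is given per volume of the solution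
- the numbers in the tables scatter with a standard deviation of 1 percentage point
- steps thought possible: coupling partner + right-handed substrate -> right-handed product; achiral form -> waste; solid reagent <-> coupling partner; left-handed substrate <-> achiral form; achiral form -> side product; coupling partner + left-handed substrate -> left-handed product; right-handed substrate <-> achiral form; 2 coupling partner -> homo dimer
- at the start none of the solid reagent is in solution
- the handed part of coupling partner does not stay in what it makes, so the products of the two hands are mirror images too

* the flask that comes out highest in amount of left-handed product, in percent of the left-handed substrate and right-handed substrate together charged, or "all alike" when all lie within 1.5 percentage points (spring / dusk / dawn / midnight / all alike)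
* left-handed product at the end, in percent of the left-handed substrate and right-handed substrate together charged, spring
* left-handed product at the end, in percent of the left-handed substrate and right-handed substrate together charged, dusk
* left-handed product at the end, in percent of the left-handed substrate and right-handed substrate together charged, dawn
* left-handed product at the end, in percent of the left-handed substrate and right-handed substrate together charged, midnight

West and north-east differ in charge and in solid reagent, yet at 25.0 min they stand at 8.2% and 8.6%, with a scatter of 1 percentage point. So coupling looks pseudo-first-order in substrate, with c(coupling partner) held up by the dissolving solid. Together these two runs climb 0.00336 min⁻¹ at −30 °C, but south-east's first reading gives 0.0180 min⁻¹ at 0 °C. Spreading that ratio evenly over the degrees, I get 0.00444 min⁻¹ at −25 °C, my starting pace: the share of the charge becoming left-handed product per minute while the curve is straight. So I put midnight at 6.67%.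

South-east is no straight line, since it gains 1.7 points in its last 10.0 min. For dawn I therefore take the midpoint of its readings at 10.0 min and 20.0 min, which gives 16.8%. I expect spring and dusk to bend sooner and end lower, though I put no figure on them, so I choose dawn.

The forecast also says dawn, with 10.5%, 10.6%, 17% and 7% for spring, dusk, dawn and midnight, holding of dusk that “substrate is already gone at the switch”.

The flasks give dawn as highest, with 8.70%, 8.70%, 16.7% and 8.02% in that order.

    coupling partner + right-handed substrate → right-handed product (k = 0.430 M⁻¹ s⁻¹, Ea = 46.0 kJ mol⁻¹)
    achiral form → waste (k = 7.80 × 10⁻⁴ s⁻¹, Ea = 92.0 kJ mol⁻¹)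
    solid reagent ⇌ coupling partner, rate k3*(cs3 - [coupling partner]) while solid is left; crystals form when [coupling partner] > cs3 (solubility = 8.60 mM, k = 0.00870 s⁻¹)
    left-handed substrate ⇌ achiral form (K = 0.550, k = 0.0880 s⁻¹, Ea = 82.0 kJ mol⁻¹, ΔH = −37.0 kJ mol⁻¹)
    achiral form → side product (k = 0.0530 s⁻¹, Ea = 88.0 kJ mol⁻¹)
    coupling partner + left-handed substrate → left-handed product (k = 1.40 M⁻¹ s⁻¹, Ea = 47.0 kJ mol⁻¹)
    right-handed substrate ⇌ achiral form (K = 0.550, k = 0.0880 s⁻¹, Ea = 82.0 kJ mol⁻¹, ΔH = −37.0 kJ mol⁻¹)
    2 coupling partner → homo dimer (k = 3.30 M⁻¹ s⁻¹, Ea = 50.0 kJ mol⁻¹)
    (constants at 25 °C)

At 15.0 min midnight has 75% of its charged left-handed substrate still there, unbound, with c(coupling partner) at 0.00755 M, and my straight line reaches 0.832 of its left-handed product. The same flask read at 25 min takes the same starting pace, which gives 11.1%. The neighbour stands at 12.8%, a ratio of 0.867, with 30.6% of the charge still left-handed substrate.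

Readings and results are calculated on assumed constants; noise was put on by code.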